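| flask | left-handed substrate | right-handed substrate | partner | precatalyst | remark | time |
|---|---|---|---|---|---|---|
| dawn | 0.10 M | 0.10 M | 0.20 M | 1 mM | the very flask that is asked about, followed so far |  |
| noon | 0.20 M | 0.20 M | 0.20 M | 1 mM | run made earlier |  |
| flask | 0.10 M | 0.10 M | 0.200 M | 1.0 mM |  | 6.0 h |

dawn run (percent of the left-handed substrate and right-handed substrate together charged)

| time / min | left-handed product / % | right-handed product / % |
|---|---|---|
| 20.0 | 10.5 | 1.1 |
| 40.0 | 22.9 | 2.2 |
| 60.0 | 33.0 | 4.8 |
| 80.0 | 42.0 | 6.5 |
| 120 | 54.4 | 6.3 |

noon run (percent of the left-handed substrate and right-handed substrate together charged)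

| time / h | left-handed product / % | right-handed product / % |
|---|---|---|
| 0.200 | 2.6 | 1.0 |
| 0.333 | 7.0 | 0 |
| 0.667 | 11.8 | 0.4 |
| 1.33 | 24.5 | 2.2 |
| 2.50 | 34.3 | 4.8 |

(standard deviation of a reading: 1 percentage point)

- free catalyst is single-handed; left-handed substrate and right-handed substrate are mirror images of each other, charged as a racemate, each of them at the stated concentration
- what was read earlier has a scatter of 1 percentage point, one standard deviation
- on the list of suspects stand: left-handed substrate <-> right-handed substrate; partner + precatalyst -> free catalyst + spent reagent; partner + catalyst intermediate B -> free catalyst + right-handed product; free catalyst + left-handed substrate <-> catalyst intermediate A; free catalyst + right-handed substrate <-> catalyst intermediate B; partner + catalyst intermediate A -> free catalyst + left-handed product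

1. the left-handed product in the flask at 6.0 h, as a percentage of the left-handed substrate and right-handed substrate together charged
2. the right-handed product in the flask at 6.0 h, as a percentage of the left-handed substrate and right-handed substrate together charged
3. the left-handed substrate in the flask at 6.0 h, as a percentage of the left-handed substrate and right-handed substrate together charged
4. the right-handed substrate in the flask at 6.0 h, as a percentage of the left-handed substrate and right-handed substrate together charged

By 120 min the dawn flask, which is the flask asked about, holds 54.4% left-handed product, more than the left-handed substrate's share of the charge, so right-handed substrate must be crossing over. Each product takes one partner, and the two substrates together equal the partner charge, so the summed product percentage reads as partner consumed, give or take the 1 mM that the precatalyst can take.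

Noon has twice the substrate, yet at 1.33 h it has made 0.107 M of product against dawn's 0.0970 M. My reckoning therefore assumes that substrate binding is fast and keeps the catalyst bound, and it lets [partner] fall in a pseudo-first-order way.

The partner decay constant, the logarithm of charged over remaining [partner] divided by the time, is 0.00778 min⁻¹ from dawn's last reading. Carried to 6.0 h, this constant reckons 6.07% of the partner left, so my products sum to 93.9%. The forecast sums lower, to 90.0%: 78.5% left-handed product, 11.5% right-handed product, 4.3% left-handed substrate and 5.7% right-handed substrate, reasoning that “The catalyst is therefore nearly saturated with substrate”.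

The flask gives 80.4% left-handed product, 9.86% right-handed product, 2.69% left-handed substrate and 6.77% right-handed substrate, each within the forecast's margin.

    left-handed substrate ⇌ right-handed substrate (k = 0.00790 min⁻¹)
    partner + precatalyst → free catalyst + spent reagent (k = 0.990 L mol⁻¹ min⁻¹)
    partner + catalyst intermediate B → free catalyst + right-handed product (k = 3.80 L mol⁻¹ min⁻¹)
    free catalyst + left-handed substrate ⇌ catalyst intermediate A (K = 200 L mol⁻¹, k = 360 L mol⁻¹ min⁻¹)
    free catalyst + right-handed substrate ⇌ catalyst intermediate B (K = 24.0 L mol⁻¹, k = 81.0 L mol⁻¹ min⁻¹)
    partner + catalyst intermediate A → free catalyst + left-handed product (k = 11.0 L mol⁻¹ min⁻¹)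

At 6.00 h this flask keeps 9.2% of its partner, against the 6.07% reckoned. In this flask catalyst intermediate A held 68.7% of the catalyst at 0.600 h, and free catalyst grew from 10.8% then to 43.8% at 6.00 h, while right-handed substrate crossed to left-handed substrate by a net 33.3% of the charge. A second flask, charged alike but with 0.050 M of partner, is reckoned at the same 6.07% of its own partner, and it keeps 4.0% at 6.00 h, with catalyst intermediate A at 83.6% of the catalyst.

The data are calculated for substances that don't exist, noise included.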